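A flat pair of curves tempts one to read a balance into them, when the question is how much of the charge can still move. Call that the remainder: the charge minus L minus J. If L and J merely take up what remains, neither can gain more in the second half of the time than the remainder standing at its start, so that figure goes to the stopping test.

the same everywhere: Q 0.028 mM (held)

|  | D | remark | time |
|---|---|---|---|
| Friday's | 5.0 × 10⁻⁴ M | the very flask that is asked about, followed so far |  |
| Saturday's | 3.4 × 10⁻⁴ M | run made earlier |  |
| flask | 5.0 × 10⁻⁴ M |  | 25 min |

Friday's run (percent of the D charged)

| time / s | L / % | J / % |
|---|---|---|
| 30.0 | 19 | 0 |
| 60.0 | 28 | 3 |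
| 90.0 | 35 | 9 |
| 120 | 41 | 9 |

Saturday's run (percent of the D charged)

| time / min | L / % | J / % |
|---|---|---|
| 2.50 | 46 | 9 |
| 5.00 | 59 | 28 |
| 8.00 | 56 | 38 |
| 10.0 | 61 | 40 |

(readings scatter by 1.5 percentage points)

- at the start none of Q is in solution
- the reaction counts as stopped when no species that holds the D changes by six tenths of a point or more over the second half of the time

* the state of affairs at 25 min: stopped, and by what, or still going (forward and back rates have come level / it is still moving / all of D has reacted)
* amount of L at 25 min, in percent of the D charged
* amount of J at 25 min, in percent of the D charged

Friday's run is the asked flask followed so far. In its first instants L reads 19% at 30.0 s and J reads 0%, so L leads and J lags. In the middle of Saturday's run, from 2.50 min to 5.00 min, J gains 19 percentage points and L gains 13 points, so J is now the faster riser. Over those times Saturday's remainder falls from 45.0% to 13.0%. Replacing that curve by one mean gives 2.01 min as the mean lifetime of the remainder.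

The error of that mean shows in Saturday's later readings. It expects 2.93% at 8.00 min against 6.00% read, yet at 10.0 min L and J already sum to 101%, so the misses fall on both sides, with 1.5 points on each reading.

Friday's flask ends its readings with a remainder of 50.0% at 120 s. Carried to 12.5 min at that mean lifetime, read in Saturday's run with its smaller charge, this gives 0.272%, under the 0.6 of a point of the test, and <0.001% at 25 min. My own reckoning therefore calls this flask stopped with D used up. Saturday's last readings split as L 60.4% and J 39.6%, and the reckoning carries that split over to this flask in spite of the different charge.

The forecast says it is still moving, with L 57% and J 43%, reasoning that “Both exceed 0.6, so strictly it is still moving”. On the state of the flask my reckoning differs from it.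

The state of the flask at 25 min is this: all of D has reacted, with L 60.8% and J 39.2%.

    G → J (k = 0.00770 /s)
    D + Z → G (k = 200 /M/s)
    D → L (k = 0.00560 /s)
    Q ⇌ Z, rate k4*(csat - [Z]) (kL = 0.100 /s)

In the asked flask D, the limiting reagent, stands at 0% at 25.0 min; at 12.5 min D and G, the species formed on the way, hold 0.547% together, twice the 0.272% carried by the mean lifetime. Z is the dissolved reagent. The neighbour flask charges 8.5 × 10⁻⁴ M of D. A full charge with mean lifetime 2.01 min keeps <0.001% at 25 min, and that flask shows D at 0%, G at 0%, L at 64.8% and J at 35.2%.

The data come from a simulation with constants of no real substance; noise was put on by code.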